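**Retrosynthetic overview**
- Numbering runs from the lactone carbonyl C1 to the aldehyde carbon C24. The last C–C bond made is C13–C14, by Negishi coupling of the alkenylzinc from alkyne 41 with vinyl iodide 16; desilylation and oxidation of C17–OH and C24–OH then give the ketone and the aldehyde.
- Fragment A (C1–C13, 16): dihydropyranone closed by ring-closing metathesis of acrylate 15; C4/C5 by Brown anti-crotylation of dienal 13; the 8Z alkene by Still–Gennari olefination; C10 by Evans alkylation.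
- Fragment B (C14–C24, 41): C16 by Marshall allenylzinc addition to aldehyde 35; C18 by Evans methylation; oxolane closed by intramolecular oxa-Michael addition of the C22 tertiary alkoxide to enoyl imide 31; C22 by Shi epoxidation and hydride opening; C20 by Evans alkylation.
- Ring order: the oxolane (step 24) and the dihydropyranone (step 12) are closed separately inside their fragments; no ring is formed after the fragment union.

Assumption: the target is made exactly as the SMILES encodes it, i.e. 4S,5R,10R,16R,18R,19R,20R,22R with 6E,8Z,12E,14E alkenes.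

**Fragment A (C1–C13)**

Step 1
Reactants: 1 (S)-4-benzyl-3-propanoyl-1,3-oxazolidin-2-one; 2 3-bromoprop-1-yne
Product: 3 (S)-4-benzyl-3-[(2R)-2-methylpent-4-ynoyl]-1,3-oxazolidin-2-one
Conditions: NaN(SiMe3)2, THF, −78 °C; then 2, −78 → −40 °C
Reagents that add atoms: none
Why: Evans asymmetric alkylation, in which the chelated sodium Z-enolate is propargylated on the face opposite the benzyl group and so sets C10 (R).

Step 2
Reactants: 3 (S)-4-benzyl-3-[(2R)-2-methylpent-4-ynoyl]-1,3-oxazolidin-2-one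
Product: 4 (2R)-2-methylpent-4-yn-1-ol
Conditions: LiBH4, H2O (1 equiv), Et2O, 0 °C
Reagents that add atoms: none
Why: Reductive cleavage of the imide gives the primary alcohol without touching the C10 stereocentre.

Step 3
Reactants: 4 (2R)-2-methylpent-4-yn-1-ol
Product: 6 (2R,4E)-5-iodo-2-methylpent-4-en-1-ol, via bis-zirconocene alkenyl alkoxide 5 (not isolated)
Conditions: Cp2Zr(H)Cl (2.2 equiv), THF, rt; then I2, 0 °C
Reagents that add atoms: iodine, II
Why: Schwartz hydrozirconation adds Zr–H syn with zirconium on the terminal carbon (the first equivalent is consumed by the OH), and iodinolysis with retention gives the E-vinyl iodide.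

Step 4
Reactants: 6 (2R,4E)-5-iodo-2-methylpent-4-en-1-ol
Product: 7 (2R,4E)-5-iodo-2-methylpent-4-enal
Conditions: Dess–Martin periodinane, pyridine, CH2Cl2, 0 °C
Reagents that add atoms: none
Why: Dess–Martin oxidation is mild enough that the α-stereocentre C10 is not epimerised when the aldehyde is used crude.

Step 5
Reactants: 8 methyl 2-[bis(2,2,2-trifluoroethoxy)phosphoryl]acetate
Product: 9 methyl 2-[bis(2,2,2-trifluoroethoxy)phosphoryl]butanoate (racemic)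
Conditions: KOt-Bu, THF, 0 °C; EtI, 0 °C → rt
Reagents that add atoms: iodoethane, CCI
Why: C-alkylation of the stabilised phosphonate carbanion gives the α-ethyl Still–Gennari reagent.

Step 6
Reactants: 7 (2R,4E)-5-iodo-2-methylpent-4-enal; 9 methyl 2-[bis(2,2,2-trifluoroethoxy)phosphoryl]butanoate
Product: 10 methyl (2Z,4R,6E)-2-ethyl-7-iodo-4-methylhepta-2,6-dienoate
Conditions: KN(SiMe3)2, 18-crown-6, THF, −78 °C
Reagents that add atoms: none
Why: Still–Gennari variant of the Horner–Wadsworth–Emmons reaction, whose fast irreversible elimination gives the Z-trisubstituted enoate (ester cis to C10), i.e. the 8Z geometry.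

Step 7
Reactants: 10 methyl (2Z,4R,6E)-2-ethyl-7-iodo-4-methylhepta-2,6-dienoate
Product: 11 (2Z,4R,6E)-2-ethyl-7-iodo-4-methylhepta-2,6-dien-1-ol
Conditions: i-Bu2AlH (2.5 equiv), CH2Cl2, −78 °C
Reagents that add atoms: none
Why: 1,2-Reduction of the enoate to the allylic alcohol leaves the alkene geometry and the vinyl iodide intact.

Step 8
Reactants: 11 (2Z,4R,6E)-2-ethyl-7-iodo-4-methylhepta-2,6-dien-1-ol
Product: 12 (2Z,4R,6E)-2-ethyl-7-iodo-4-methylhepta-2,6-dienal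
Conditions: MnO2 (excess), CH2Cl2, rt
Reagents that add atoms: none
Why: Neutral allylic oxidation with MnO2 gives the enal without Z to E isomerisation.

Step 9
Reactants: 12 (2Z,4R,6E)-2-ethyl-7-iodo-4-methylhepta-2,6-dienal
Product: 13 (2E,4Z,6R,8E)-4-ethyl-9-iodo-6-methylnona-2,4,8-trienal
Conditions: Ph3P=CHCHO, toluene, 80 °C
Reagents that add atoms: (triphenylphosphoranylidene)acetaldehyde, O=CC=P(c1ccccc1)(c1ccccc1)c1ccccc1
Why: Wittig reaction with a stabilised ylide gives the E-configured C6=C7 bond and the C5 aldehyde in one operation.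

Step 10
Reactants: 13 (2E,4Z,6R,8E)-4-ethyl-9-iodo-6-methylnona-2,4,8-trienal
Product: 14 (3S,4R,5E,7Z,9R,11E)-7-ethyl-12-iodo-3,9-dimethyldodeca-1,5,7,11-tetraen-4-ol
Conditions: trans-but-2-ene, n-BuLi, KOt-Bu, THF, −78 → −45 °C; (−)-Ipc2BOMe, BF3·OEt2, −78 °C; then 13, −78 °C; NaOH, H2O2
Reagents that add atoms: (E)-crotyldiisopinocampheylborane made in the flask from trans-but-2-ene, C/C=C/CB([C@@H]1C[C@@H]2C[C@H]([C@H]1C)C2(C)C)[C@@H]1C[C@@H]2C[C@H]([C@H]1C)C2(C)C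
Why: Brown crotylboration through a chair transition state, in which the E-crotyl geometry gives the anti pair and the Ipc groups from (+)-α-pinene direct attack to the si face, setting C4 (S) and C5 (R).

Step 11
Reactants: 14 (3S,4R,5E,7Z,9R,11E)-7-ethyl-12-iodo-3,9-dimethyldodeca-1,5,7,11-tetraen-4-ol
Product: 15 (3S,4R,5E,7Z,9R,11E)-7-ethyl-12-iodo-3,9-dimethyldodeca-1,5,7,11-tetraen-4-yl prop-2-enoate
Conditions: acryloyl chloride, i-Pr2NEt, DMAP (cat.), CH2Cl2, −78 → 0 °C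
Reagents that add atoms: acryloyl chloride, C=CC(=O)Cl
Why: O-Acylation under buffered conditions installs the second terminal alkene without ionising the dienyl carbinol.

Step 12
Reactants: 15 (3S,4R,5E,7Z,9R,11E)-7-ethyl-12-iodo-3,9-dimethyldodeca-1,5,7,11-tetraen-4-yl prop-2-enoate
Product: 16 (5S,6R)-6-[(1E,3Z,5R,7E)-3-ethyl-8-iodo-5-methylocta-1,3,7-trien-1-yl]-5-methyl-5,6-dihydro-2H-pyran-2-one
Conditions: second-generation Grubbs catalyst (5 mol %), CH2Cl2 (5 mM), 40 °C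
Reagents that add atoms: none
Why: Ring-closing metathesis joins the only two monosubstituted alkenes (vinyl and acrylate) into the six-membered unsaturated lactone, while the internal diene and the iodoalkene stay out of the reaction.

**Fragment B (C14–C24)**

Step 13
Reactants: 17 3-methylbut-2-en-1-ol
Product: 18 tert-butyldimethyl[(3-methylbut-2-en-1-yl)oxy]silane
Conditions: TBSCl, imidazole, CH2Cl2, rt
Reagents that add atoms: tert-butyldimethylsilyl chloride, CC(C)(C)[Si](C)(C)Cl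
Why: Silylation protects the future C24 oxygen through the base and hydride steps that follow.

Step 14
Reactants: 18 tert-butyldimethyl[(3-methylbut-2-en-1-yl)oxy]silane
Product: 19 (2E)-4-[(tert-butyldimethylsilyl)oxy]-2-methylbut-2-en-1-ol
Conditions: SeO2 (0.1 equiv), t-BuOOH, salicylic acid (cat.), CH2Cl2, rt
Reagents that add atoms: tert-butyl hydroperoxide, CC(C)(C)OO
Why: Catalytic SeO2 allylic oxidation (ene reaction then [2,3]-sigmatropic shift) hydroxylates the E-methyl group selectively.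

Step 15
Reactants: 19 (2E)-4-[(tert-butyldimethylsilyl)oxy]-2-methylbut-2-en-1-ol
Product: 20 {[(2E)-4-bromo-3-methylbut-2-en-1-yl]oxy}(tert-butyl)dimethylsilane
Conditions: CBr4, PPh3, CH2Cl2, 0 °C
Reagents that add atoms: tetrabromomethane, BrC(Br)(Br)Br
Why: Appel bromination displaces the primary allylic alcohol by SN2 without allylic transposition or loss of the E geometry.

Step 16
Reactants: 1 (S)-4-benzyl-3-propanoyl-1,3-oxazolidin-2-one; 20 {[(2E)-4-bromo-3-methylbut-2-en-1-yl]oxy}(tert-butyl)dimethylsilane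
Product: 21 (S)-4-benzyl-3-[(2R,4E)-6-[(tert-butyldimethylsilyl)oxy]-2,4-dimethylhex-4-enoyl]-1,3-oxazolidin-2-one
Conditions: NaN(SiMe3)2, THF, −78 °C; then 20, −78 → −30 °C
Reagents that add atoms: none
Why: Evans asymmetric alkylation with the reactive allylic bromide sets C20 (R) by attack anti to the benzyl group of the chelated Z-enolate.

Step 17
Reactants: 21 (S)-4-benzyl-3-[(2R,4E)-6-[(tert-butyldimethylsilyl)oxy]-2,4-dimethylhex-4-enoyl]-1,3-oxazolidin-2-one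
Product: 22 (2R,4E)-6-[(tert-butyldimethylsilyl)oxy]-2,4-dimethylhex-4-en-1-ol
Conditions: LiBH4, H2O (1 equiv), Et2O, 0 °C
Reagents that add atoms: none
Why: Reductive removal of the auxiliary gives the C19 primary alcohol with the silyl ether and alkene untouched.

Step 18
Reactants: 22 (2R,4E)-6-[(tert-butyldimethylsilyl)oxy]-2,4-dimethylhex-4-en-1-ol
Product: 23 (2R)-3-[(2R,3R)-3-{[(tert-butyldimethylsilyl)oxy]methyl}-2-methyloxiran-2-yl]-2-methylpropan-1-ol
Conditions: D-fructose-derived Shi ketone (0.3 equiv), Oxone (2KHSO5·KHSO4·K2SO4), K2CO3, Bu4NHSO4 (cat.), MeCN–CH2(OMe)2–aq. Na2B4O7 buffer, 0 °C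
Reagents that add atoms: potassium peroxymonosulfate, [K+].OOS(=O)(=O)[O-]
Why: Shi asymmetric epoxidation, in which the chiral dioxirane attacks the trisubstituted E-alkene through a spiro transition state to give the (R,R)-epoxide under reagent control and so fixes C22; the basic medium keeps the hydroxy epoxide from cyclising.

Step 19
Reactants: 23 (2R)-3-[(2R,3R)-3-{[(tert-butyldimethylsilyl)oxy]methyl}-2-methyloxiran-2-yl]-2-methylpropan-1-ol
Product: 24 (2R,4R)-6-[(tert-butyldimethylsilyl)oxy]-2,4-dimethylhexane-1,4-diol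
Conditions: LiEt3BH (3 equiv), THF, 0 °C → rt
Reagents that add atoms: none
Why: SN2 hydride opening at the less substituted epoxide carbon C23 leaves the C22–O bond untouched, so the tertiary alcohol keeps the (R) configuration.

Step 20
Reactants: 24 (2R,4R)-6-[(tert-butyldimethylsilyl)oxy]-2,4-dimethylhexane-1,4-diol
Product: 26 (3R,5R)-5-{2-[(tert-butyldimethylsilyl)oxy]ethyl}-3,5-dimethyloxolan-2-ol (both anomers), via hydroxy aldehyde 25 (not isolated)
Conditions: IBX (2-iodoxybenzoic acid), DMSO, rt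
Reagents that add atoms: none
Why: IBX oxidises the primary alcohol of a 1,4-diol and stops at the γ-lactol formed when the tertiary hydroxyl adds to the new aldehyde.

Step 21
Reactants: 27 (R)-4-benzyl-1,3-oxazolidin-2-one
Product: 28 (R)-4-benzyl-3-(2-bromoacetyl)-1,3-oxazolidin-2-one
Conditions: n-BuLi, THF, −78 °C; BrCH2COBr
Reagents that add atoms: bromoacetyl bromide, BrCC(Br)=O
Why: N-Acylation of the lithiated oxazolidinone by the acyl bromide is faster than displacement at the CH2Br carbon.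

Step 22
Reactants: 28 (R)-4-benzyl-3-(2-bromoacetyl)-1,3-oxazolidin-2-one
Product: 30 (R)-4-benzyl-3-[(triphenylphosphoranylidene)acetyl]-1,3-oxazolidin-2-one, via phosphonium bromide 29 (not isolated)
Conditions: PPh3, toluene, rt; then Et3N, CH2Cl2, 0 °C
Reagents that add atoms: triphenylphosphine, c1ccc(cc1)P(c1ccccc1)c1ccccc1
Why: SN2 quaternisation followed by deprotonation of the acidic α-CH2 gives the stabilised Wittig ylide that carries the auxiliary needed for C18.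

Step 23
Reactants: 26 (3R,5R)-5-{2-[(tert-butyldimethylsilyl)oxy]ethyl}-3,5-dimethyloxolan-2-ol; 30 (R)-4-benzyl-3-[(triphenylphosphoranylidene)acetyl]-1,3-oxazolidin-2-one
Product: 31 (R)-4-benzyl-3-[(2E,4R,6R)-8-[(tert-butyldimethylsilyl)oxy]-6-hydroxy-4,6-dimethyloct-2-enoyl]-1,3-oxazolidin-2-one
Conditions: toluene, 90 °C
Reagents that add atoms: none
Why: Wittig olefination of the open hydroxy-aldehyde tautomer of the lactol with a stabilised ylide gives the E-enoyl imide and frees the C22 tertiary hydroxyl.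

Step 24
Reactants: 31 (R)-4-benzyl-3-[(2E,4R,6R)-8-[(tert-butyldimethylsilyl)oxy]-6-hydroxy-4,6-dimethyloct-2-enoyl]-1,3-oxazolidin-2-one
Product: 32 (R)-4-benzyl-3-{[(2S,3R,5R)-5-{2-[(tert-butyldimethylsilyl)oxy]ethyl}-3,5-dimethyloxolan-2-yl]acetyl}-1,3-oxazolidin-2-one
Conditions: KOt-Bu (0.2 equiv), THF, −20 → 0 °C
Reagents that add atoms: none
Why: Intramolecular oxa-Michael addition (5-exo-trig) of the tertiary alkoxide to the enoyl imide closes the oxolane reversibly, and the 2,3-trans ring with the C20 methyl pseudo-equatorial is favoured kinetically and thermodynamically, which sets C19.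

Step 25
Reactants: 32 (R)-4-benzyl-3-{[(2S,3R,5R)-5-{2-[(tert-butyldimethylsilyl)oxy]ethyl}-3,5-dimethyloxolan-2-yl]acetyl}-1,3-oxazolidin-2-one
Product: 33 (R)-4-benzyl-3-{(2R)-2-[(2R,3R,5R)-5-{2-[(tert-butyldimethylsilyl)oxy]ethyl}-3,5-dimethyloxolan-2-yl]propanoyl}-1,3-oxazolidin-2-one
Conditions: NaN(SiMe3)2, THF, −78 °C; MeI, −78 °C
Reagents that add atoms: iodomethane, CI
Why: Evans asymmetric alkylation, in which the chelated Z-enolate is methylated anti to the benzyl group of the (R)-auxiliary and so sets C18 (R) under reagent control.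

Step 26
Reactants: 33 (R)-4-benzyl-3-{(2R)-2-[(2R,3R,5R)-5-{2-[(tert-butyldimethylsilyl)oxy]ethyl}-3,5-dimethyloxolan-2-yl]propanoyl}-1,3-oxazolidin-2-one
Product: 34 (2S)-2-[(2R,3R,5R)-5-{2-[(tert-butyldimethylsilyl)oxy]ethyl}-3,5-dimethyloxolan-2-yl]propan-1-ol
Conditions: LiBH4, H2O (1 equiv), Et2O, 0 °C
Reagents that add atoms: none
Why: Reductive cleavage of the imide gives the C17 alcohol without epimerising C18 (the descriptor changes only through CIP priorities).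

Step 27
Reactants: 34 (2S)-2-[(2R,3R,5R)-5-{2-[(tert-butyldimethylsilyl)oxy]ethyl}-3,5-dimethyloxolan-2-yl]propan-1-ol
Product: 35 (2R)-2-[(2R,3R,5R)-5-{2-[(tert-butyldimethylsilyl)oxy]ethyl}-3,5-dimethyloxolan-2-yl]propanal
Conditions: Dess–Martin periodinane, pyridine, CH2Cl2, 0 °C
Reagents that add atoms: none
Why: Buffered Dess–Martin oxidation gives the α-branched aldehyde, which is used at once so that C18 is not epimerised.

Step 28
Reactants: 36 (S)-but-3-yn-2-ol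
Product: 37 (S)-but-3-yn-2-yl methanesulfonate
Conditions: MsCl, Et3N, CH2Cl2, −78 °C
Reagents that add atoms: methanesulfonyl chloride, CS(=O)(=O)Cl
Why: O-Sulfonylation activates the propargylic position with retention for the palladium-mediated SN2′ step.

Step 29
Reactants: 35 (2R)-2-[(2R,3R,5R)-5-{2-[(tert-butyldimethylsilyl)oxy]ethyl}-3,5-dimethyloxolan-2-yl]propanal; 37 (S)-but-3-yn-2-yl methanesulfonate
Product: 39 (2S,3R,4R)-2-[(2R,3R,5R)-5-{2-[(tert-butyldimethylsilyl)oxy]ethyl}-3,5-dimethyloxolan-2-yl]-4-methylhex-5-yn-3-ol, via allenylzinc mesylate 38 (not isolated)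
Conditions: Pd(OAc)2 (5 mol %), PPh3 (5 mol %), Et2Zn (3 equiv), THF, −78 → −20 °C
Reagents that add atoms: none
Why: Marshall propargylation, in which zerovalent palladium displaces the mesylate anti (SN2′), transmetalation gives the allenylzinc, and cyclic SE2′ addition gives the anti adduct with net inversion, setting C16 (R); the C17 carbinol is oxidised later.

Step 30
Reactants: 39 (2S,3R,4R)-2-[(2R,3R,5R)-5-{2-[(tert-butyldimethylsilyl)oxy]ethyl}-3,5-dimethyloxolan-2-yl]-4-methylhex-5-yn-3-ol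
Product: 40 tert-butyl{2-[(2R,4R,5R)-2,4-dimethyl-5-[(2R,3R,4R)-4-methyl-3-[(triethylsilyl)oxy]hex-5-yn-2-yl]oxolan-2-yl]ethoxy}dimethylsilane
Conditions: TESOTf, 2,6-lutidine, CH2Cl2, −78 °C
Reagents that add atoms: triethylsilyl trifluoromethanesulfonate, CC[Si](CC)(CC)OS(=O)(=O)C(F)(F)F
Why: The silyl triflate protects the hindered C17 hydroxyl so that it survives acetylide formation and the organometallic coupling.

Step 31
Reactants: 40 tert-butyl{2-[(2R,4R,5R)-2,4-dimethyl-5-[(2R,3R,4R)-4-methyl-3-[(triethylsilyl)oxy]hex-5-yn-2-yl]oxolan-2-yl]ethoxy}dimethylsilane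
Product: 41 tert-butyl{2-[(2R,4R,5R)-2,4-dimethyl-5-[(2R,3R,4R)-4-methyl-3-[(triethylsilyl)oxy]hept-5-yn-2-yl]oxolan-2-yl]ethoxy}dimethylsilane
Conditions: n-BuLi, THF, −78 °C; MeI, −78 °C → rt
Reagents that add atoms: iodomethane, CI
Why: Methylation of the lithium acetylide introduces the C14 methyl group and gives the internal alkyne whose hydrometalation is regioselective.

**Fragment union and endgame**

Step 32
Reactants: 41 tert-butyl{2-[(2R,4R,5R)-2,4-dimethyl-5-[(2R,3R,4R)-4-methyl-3-[(triethylsilyl)oxy]hept-5-yn-2-yl]oxolan-2-yl]ethoxy}dimethylsilane; 16 (5S,6R)-6-[(1E,3Z,5R,7E)-3-ethyl-8-iodo-5-methylocta-1,3,7-trien-1-yl]-5-methyl-5,6-dihydro-2H-pyran-2-one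
Product: 44 (5S,6R)-6-[(1E,3Z,5R,7E,9E,11R,12R,13R)-13-[(2R,3R,5R)-5-{2-[(tert-butyldimethylsilyl)oxy]ethyl}-3,5-dimethyloxolan-2-yl]-3-ethyl-5,9,11-trimethyl-12-[(triethylsilyl)oxy]tetradeca-1,3,7,9-tetraen-1-yl]-5-methyl-5,6-dihydro-2H-pyran-2-one, via alkenylzirconocene chloride 42 (not isolated), via alkenylzinc chloride 43 (not isolated)
Conditions: Cp2Zr(H)Cl (1.1 equiv), THF, 50 °C; ZnCl2 (1.2 equiv), 0 °C; then 16 (0.8 equiv), Pd(PPh3)4 (5 mol %), rt
Reagents that add atoms: none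
Why: Syn hydrozirconation places zirconium on the less hindered C14, and zirconium-to-zinc transmetalation followed by Negishi coupling proceeds with retention at both alkenes to give the 12E,14E diene while the lactone is tolerated.

Step 33
Reactants: 44 the bis-silyl ether from step 32
Product: 45 (5S,6R)-6-[(1E,3Z,5R,7E,9E,11R,12R,13S)-3-ethyl-12-hydroxy-13-[(2R,3R,5R)-5-(2-hydroxyethyl)-3,5-dimethyloxolan-2-yl]-5,9,11-trimethyltetradeca-1,3,7,9-tetraen-1-yl]-5-methyl-5,6-dihydro-2H-pyran-2-one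
Conditions: HF·pyridine, pyridine, THF, 0 °C → rt
Reagents that add atoms: none
Why: Buffered fluoride-mediated desilylation removes both silyl ethers without touching the lactone or the dienes.

Step 34
Reactants: 45 the diol from step 33
Product: 46 (5S,6R)-6-[(1E,3Z,5R,7E,9E,11R,13R)-13-[(2R,3R,5R)-3,5-dimethyl-5-(2-oxoethyl)oxolan-2-yl]-3-ethyl-5,9,11-trimethyl-12-oxotetradeca-1,3,7,9-tetraen-1-yl]-5-methyl-5,6-dihydro-2H-pyran-2-one
Conditions: Dess–Martin periodinane (3 equiv), pyridine, CH2Cl2, 0 °C → rt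
Reagents that add atoms: none
Why: Double Dess–Martin oxidation under non-basic conditions turns C17–OH into the ketone and C24–OH into the aldehyde without epimerising C16 or C18 and without β-elimination of the ring oxygen.

**Compound list**

1 | (S)-4-benzyl-3-propanoyl-1,3-oxazolidin-2-one | CCC(=O)N1[C@@H](Cc2ccccc2)COC1=O | starting material
2 | 3-bromoprop-1-yne | C#CCBr | starting material
3 | (S)-4-benzyl-3-[(2R)-2-methylpent-4-ynoyl]-1,3-oxazolidin-2-one | C#CC[C@@H](C)C(=O)N1[C@@H](Cc2ccccc2)COC1=O | intermediate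
4 | (2R)-2-methylpent-4-yn-1-ol | C#CC[C@@H](C)CO | intermediate
5 | bis-zirconocene alkenyl alkoxide: 6 with O–ZrCp2Cl in place of O–H and C–ZrCp2Cl in place of C–I | C[C@@H](CO[Zr](Cl)(C1C=CC=C1)C1C=CC=C1)C/C=C/[Zr](Cl)(C1C=CC=C1)C1C=CC=C1 | intermediate
6 | (2R,4E)-5-iodo-2-methylpent-4-en-1-ol | OC[C@H](C)C/C=C/I | intermediate
7 | (2R,4E)-5-iodo-2-methylpent-4-enal | O=C[C@H](C)C/C=C/I | intermediate
8 | methyl 2-[bis(2,2,2-trifluoroethoxy)phosphoryl]acetate | COC(=O)CP(=O)(OCC(F)(F)F)OCC(F)(F)F | starting material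
9 | methyl 2-[bis(2,2,2-trifluoroethoxy)phosphoryl]butanoate (racemic) | CCC(C(=O)OC)P(=O)(OCC(F)(F)F)OCC(F)(F)F | intermediate
10 | methyl (2Z,4R,6E)-2-ethyl-7-iodo-4-methylhepta-2,6-dienoate | CCC(=C/[C@H](C)C/C=C/I)/C(=O)OC | intermediate
11 | (2Z,4R,6E)-2-ethyl-7-iodo-4-methylhepta-2,6-dien-1-ol | CCC(=C/[C@H](C)C/C=C/I)/CO | intermediate
12 | (2Z,4R,6E)-2-ethyl-7-iodo-4-methylhepta-2,6-dienal | CCC(=C/[C@H](C)C/C=C/I)/C=O | intermediate
13 | (2E,4Z,6R,8E)-4-ethyl-9-iodo-6-methylnona-2,4,8-trienal | CCC(=C/[C@H](C)C/C=C/I)/C=C/C=O | intermediate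
14 | (3S,4R,5E,7Z,9R,11E)-7-ethyl-12-iodo-3,9-dimethyldodeca-1,5,7,11-tetraen-4-ol | CCC(=C/[C@H](C)C/C=C/I)/C=C/[C@@H](O)[C@@H](C)C=C | intermediate
15 | (3S,4R,5E,7Z,9R,11E)-7-ethyl-12-iodo-3,9-dimethyldodeca-1,5,7,11-tetraen-4-yl prop-2-enoate | CCC(=C/[C@H](C)C/C=C/I)/C=C/[C@@H](OC(=O)C=C)[C@@H](C)C=C | intermediate
16 | (5S,6R)-6-[(1E,3Z,5R,7E)-3-ethyl-8-iodo-5-methylocta-1,3,7-trien-1-yl]-5-methyl-5,6-dihydro-2H-pyran-2-one | CCC(=C/[C@H](C)C/C=C/I)/C=C/[C@H]1OC(=O)C=C[C@@H]1C | intermediate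
17 | 3-methylbut-2-en-1-ol | CC(C)=CCO | starting material
18 | tert-butyldimethyl[(3-methylbut-2-en-1-yl)oxy]silane | CC(C)=CCO[Si](C)(C)C(C)(C)C | intermediate
19 | (2E)-4-[(tert-butyldimethylsilyl)oxy]-2-methylbut-2-en-1-ol | OC/C(C)=C/CO[Si](C)(C)C(C)(C)C | intermediate
20 | {[(2E)-4-bromo-3-methylbut-2-en-1-yl]oxy}(tert-butyl)dimethylsilane | BrC/C(C)=C/CO[Si](C)(C)C(C)(C)C | intermediate
21 | (S)-4-benzyl-3-[(2R,4E)-6-[(tert-butyldimethylsilyl)oxy]-2,4-dimethylhex-4-enoyl]-1,3-oxazolidin-2-one | C[C@H](C/C(C)=C/CO[Si](C)(C)C(C)(C)C)C(=O)N1[C@@H](Cc2ccccc2)COC1=O | intermediate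
22 | (2R,4E)-6-[(tert-butyldimethylsilyl)oxy]-2,4-dimethylhex-4-en-1-ol | OC[C@H](C)C/C(C)=C/CO[Si](C)(C)C(C)(C)C | intermediate
23 | (2R)-3-[(2R,3R)-3-{[(tert-butyldimethylsilyl)oxy]methyl}-2-methyloxiran-2-yl]-2-methylpropan-1-ol | OC[C@H](C)C[C@@]1(C)O[C@@H]1CO[Si](C)(C)C(C)(C)C | intermediate
24 | (2R,4R)-6-[(tert-butyldimethylsilyl)oxy]-2,4-dimethylhexane-1,4-diol | OC[C@H](C)C[C@@](C)(O)CCO[Si](C)(C)C(C)(C)C | intermediate
25 | (2R,4R)-6-[(tert-butyldimethylsilyl)oxy]-4-hydroxy-2,4-dimethylhexanal | O=C[C@H](C)C[C@@](C)(O)CCO[Si](C)(C)C(C)(C)C | intermediate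
26 | (3R,5R)-5-{2-[(tert-butyldimethylsilyl)oxy]ethyl}-3,5-dimethyloxolan-2-ol (both anomers) | OC1O[C@@](C)(CCO[Si](C)(C)C(C)(C)C)C[C@H]1C | intermediate
27 | (R)-4-benzyl-1,3-oxazolidin-2-one | O=C1N[C@H](Cc2ccccc2)CO1 | starting material
28 | (R)-4-benzyl-3-(2-bromoacetyl)-1,3-oxazolidin-2-one | BrCC(=O)N1[C@H](Cc2ccccc2)COC1=O | intermediate
29 | {2-[(4R)-4-benzyl-2-oxo-1,3-oxazolidin-3-yl]-2-oxoethyl}triphenylphosphonium bromide | [Br-].O=C(C[P+](c1ccccc1)(c1ccccc1)c1ccccc1)N1[C@H](Cc2ccccc2)COC1=O | intermediate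
30 | (R)-4-benzyl-3-[(triphenylphosphoranylidene)acetyl]-1,3-oxazolidin-2-one | O=C(C=P(c1ccccc1)(c1ccccc1)c1ccccc1)N1[C@H](Cc2ccccc2)COC1=O | intermediate
31 | (R)-4-benzyl-3-[(2E,4R,6R)-8-[(tert-butyldimethylsilyl)oxy]-6-hydroxy-4,6-dimethyloct-2-enoyl]-1,3-oxazolidin-2-one | O=C(/C=C/[C@H](C)C[C@@](C)(O)CCO[Si](C)(C)C(C)(C)C)N1[C@H](Cc2ccccc2)COC1=O | intermediate
32 | (R)-4-benzyl-3-{[(2S,3R,5R)-5-{2-[(tert-butyldimethylsilyl)oxy]ethyl}-3,5-dimethyloxolan-2-yl]acetyl}-1,3-oxazolidin-2-one | O=C(C[C@@H]1O[C@@](C)(CCO[Si](C)(C)C(C)(C)C)C[C@H]1C)N1[C@H](Cc2ccccc2)COC1=O | intermediate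
33 | (R)-4-benzyl-3-{(2R)-2-[(2R,3R,5R)-5-{2-[(tert-butyldimethylsilyl)oxy]ethyl}-3,5-dimethyloxolan-2-yl]propanoyl}-1,3-oxazolidin-2-one | O=C([C@H](C)[C@@H]1O[C@@](C)(CCO[Si](C)(C)C(C)(C)C)C[C@H]1C)N1[C@H](Cc2ccccc2)COC1=O | intermediate
34 | (2S)-2-[(2R,3R,5R)-5-{2-[(tert-butyldimethylsilyl)oxy]ethyl}-3,5-dimethyloxolan-2-yl]propan-1-ol | OC[C@H](C)[C@@H]1O[C@@](C)(CCO[Si](C)(C)C(C)(C)C)C[C@H]1C | intermediate
35 | (2R)-2-[(2R,3R,5R)-5-{2-[(tert-butyldimethylsilyl)oxy]ethyl}-3,5-dimethyloxolan-2-yl]propanal | O=C[C@H](C)[C@@H]1O[C@@](C)(CCO[Si](C)(C)C(C)(C)C)C[C@H]1C | intermediate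
36 | (S)-but-3-yn-2-ol | C[C@H](O)C#C | starting material
37 | (S)-but-3-yn-2-yl methanesulfonate | C[C@H](OS(C)(=O)=O)C#C | intermediate
38 | (aR)-buta-1,2-dien-1-ylzinc methanesulfonate | [H]C(C)=[C@@]=C([H])[Zn]OS(C)(=O)=O | intermediate
39 | (2S,3R,4R)-2-[(2R,3R,5R)-5-{2-[(tert-butyldimethylsilyl)oxy]ethyl}-3,5-dimethyloxolan-2-yl]-4-methylhex-5-yn-3-ol | C#C[C@@H](C)[C@@H](O)[C@H](C)[C@@H]1O[C@@](C)(CCO[Si](C)(C)C(C)(C)C)C[C@H]1C | intermediate
40 | tert-butyl{2-[(2R,4R,5R)-2,4-dimethyl-5-[(2R,3R,4R)-4-methyl-3-[(triethylsilyl)oxy]hex-5-yn-2-yl]oxolan-2-yl]ethoxy}dimethylsilane | C#C[C@@H](C)[C@@H](O[Si](CC)(CC)CC)[C@H](C)[C@@H]1O[C@@](C)(CCO[Si](C)(C)C(C)(C)C)C[C@H]1C | intermediate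
41 | tert-butyl{2-[(2R,4R,5R)-2,4-dimethyl-5-[(2R,3R,4R)-4-methyl-3-[(triethylsilyl)oxy]hept-5-yn-2-yl]oxolan-2-yl]ethoxy}dimethylsilane | CC#C[C@@H](C)[C@@H](O[Si](CC)(CC)CC)[C@H](C)[C@@H]1O[C@@](C)(CCO[Si](C)(C)C(C)(C)C)C[C@H]1C | intermediate
42 | chlorobis(cyclopentadienyl)[(2E,4R,5R,6R)-6-[(2R,3R,5R)-5-{2-[(tert-butyldimethylsilyl)oxy]ethyl}-3,5-dimethyloxolan-2-yl]-4-methyl-5-[(triethylsilyl)oxy]hept-2-en-2-yl]zirconium | Cl[Zr](C1C=CC=C1)(C1C=CC=C1)/C(C)=C/[C@@H](C)[C@@H](O[Si](CC)(CC)CC)[C@H](C)[C@@H]1O[C@@](C)(CCO[Si](C)(C)C(C)(C)C)C[C@H]1C | intermediate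
43 | chloro[(2E,4R,5R,6R)-6-[(2R,3R,5R)-5-{2-[(tert-butyldimethylsilyl)oxy]ethyl}-3,5-dimethyloxolan-2-yl]-4-methyl-5-[(triethylsilyl)oxy]hept-2-en-2-yl]zinc | Cl[Zn]/C(C)=C/[C@@H](C)[C@@H](O[Si](CC)(CC)CC)[C@H](C)[C@@H]1O[C@@](C)(CCO[Si](C)(C)C(C)(C)C)C[C@H]1C | intermediate
44 | (5S,6R)-6-[(1E,3Z,5R,7E,9E,11R,12R,13R)-13-[(2R,3R,5R)-5-{2-[(tert-butyldimethylsilyl)oxy]ethyl}-3,5-dimethyloxolan-2-yl]-3-ethyl-5,9,11-trimethyl-12-[(triethylsilyl)oxy]tetradeca-1,3,7,9-tetraen-1-yl]-5-methyl-5,6-dihydro-2H-pyran-2-one | CCC(=C/[C@H](C)C/C=C/C(C)=C/[C@@H](C)[C@@H](O[Si](CC)(CC)CC)[C@H](C)[C@@H]1O[C@@](C)(CCO[Si](C)(C)C(C)(C)C)C[C@H]1C)/C=C/[C@H]1OC(=O)C=C[C@@H]1C | intermediate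
45 | (5S,6R)-6-[(1E,3Z,5R,7E,9E,11R,12R,13S)-3-ethyl-12-hydroxy-13-[(2R,3R,5R)-5-(2-hydroxyethyl)-3,5-dimethyloxolan-2-yl]-5,9,11-trimethyltetradeca-1,3,7,9-tetraen-1-yl]-5-methyl-5,6-dihydro-2H-pyran-2-one | CCC(=C/[C@H](C)C/C=C/C(C)=C/[C@@H](C)[C@@H](O)[C@H](C)[C@@H]1O[C@@](C)(CCO)C[C@H]1C)/C=C/[C@H]1OC(=O)C=C[C@@H]1C | intermediate
46 | (5S,6R)-6-[(1E,3Z,5R,7E,9E,11R,13R)-13-[(2R,3R,5R)-3,5-dimethyl-5-(2-oxoethyl)oxolan-2-yl]-3-ethyl-5,9,11-trimethyl-12-oxotetradeca-1,3,7,9-tetraen-1-yl]-5-methyl-5,6-dihydro-2H-pyran-2-one | CCC(=C/[C@H](C)C/C=C/C(C)=C/[C@@H](C)C(=O)[C@H](C)[C@@H]1O[C@@](C)(CC=O)C[C@H]1C)/C=C/[C@H]1OC(=O)C=C[C@@H]1C | target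

**Step count and risks**

Total step count: 34. Longest linear sequence: 19 steps (13–20, 23–27, 29–34, from 17 to 46), which is 56 % of the total.

The three steps most likely to fail:

Step 25 (with step 24). The sodium enolate of the β-alkoxy imide 32 can open the oxolane by E1cB elimination, and this would erode C18 or C19. The fallback sets out from lactol 26 and comes back at alcohol 34. Lactol 26 is acetylated (Ac2O, pyridine) to the lactol acetate F6. The chlorotitanium enolate of (S)-4-isopropyl-3-propanoyl-1,3-thiazolidine-2-thione (TiCl4, i-Pr2NEt, CH2Cl2, −78 °C) is then added to the oxocarbenium ion released from F6 with SnCl4. This forms the C18–C19 bond directly: the auxiliary fixes C18 and attack anti to the C20 methyl fixes C19, giving the thioimide F7. LiBH4 then removes the auxiliary to give 34.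

Step 32. Hydrozirconation of the internal alkyne may be incompletely regioselective, and residual Zr–H can attack the lactone of 16 in the one-pot coupling. The fallback sets out from alkyne 41 and comes back at 44. Hydrozirconation and iodinolysis (Cp2Zr(H)Cl, THF, 50 °C; I2) give the isolable (E)-vinyl iodide F8, which is purified. Lithium–iodine exchange and stannylation (t-BuLi, Et2O, −78 °C; Bu3SnCl) give the vinylstannane F9. A Stille coupling of F9 with 16 under neutral conditions (Pd2(dba)3, AsPh3, DMF, 40 °C) then gives 44.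

Step 18. Shi epoxidation of the hydroxy alkene 22 may give only moderate facial selectivity, and the δ-hydroxy epoxide 23 can cyclise on handling. The fallback sets out from 22 and comes back at 24. Alcohol 22 is protected (NaH, PMBCl) as the 4-methoxybenzyl ether F1, and Bu4NF frees the allylic alcohol F2. Sharpless asymmetric epoxidation (Ti(Oi-Pr)4, D-(−)-diethyl tartrate, t-BuOOH, −20 °C) gives the (2R,3R)-epoxy alcohol F3. Hydroxyl-directed opening at C23 with NaAlH2(OCH2CH2OMe)2 gives the 1,3-diol F4, and TBSCl with imidazole silylates the primary hydroxyl to give F5. DDQ then removes the 4-methoxybenzyl group to give 24.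

Further compounds
F1 | step 18 | tert-butyl{[(2E,5R)-6-[(4-methoxybenzyl)oxy]-3,5-dimethylhex-2-en-1-yl]oxy}dimethylsilane | COc1ccc(COC[C@H](C)C/C(C)=C/CO[Si](C)(C)C(C)(C)C)cc1
F2 | step 18 | (2E,5R)-6-[(4-methoxybenzyl)oxy]-3,5-dimethylhex-2-en-1-ol | COc1ccc(COC[C@H](C)C/C(C)=C/CO)cc1
F3 | step 18 | {(2R,3R)-3-[(2R)-3-[(4-methoxybenzyl)oxy]-2-methylpropyl]-3-methyloxiran-2-yl}methanol | COc1ccc(COC[C@H](C)C[C@@]2(C)O[C@@H]2CO)cc1
F4 | step 18 | (3R,5R)-6-[(4-methoxybenzyl)oxy]-3,5-dimethylhexane-1,3-diol | COc1ccc(COC[C@H](C)C[C@@](C)(O)CCO)cc1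
F5 | step 18 | (3R,5R)-1-[(tert-butyldimethylsilyl)oxy]-6-[(4-methoxybenzyl)oxy]-3,5-dimethylhexan-3-ol | COc1ccc(COC[C@H](C)C[C@@](C)(O)CCO[Si](C)(C)C(C)(C)C)cc1
F6 | step 25 | (3R,5R)-5-{2-[(tert-butyldimethylsilyl)oxy]ethyl}-3,5-dimethyloxolan-2-yl acetate (both anomers) | CC(=O)OC1O[C@@](C)(CCO[Si](C)(C)C(C)(C)C)C[C@H]1C
F7 | step 25 | (2R)-2-[(2R,3R,5R)-5-{2-[(tert-butyldimethylsilyl)oxy]ethyl}-3,5-dimethyloxolan-2-yl]-1-[(4S)-4-isopropyl-2-thioxo-1,3-thiazolidin-3-yl]propan-1-one | O=C([C@H](C)[C@@H]1O[C@@](C)(CCO[Si](C)(C)C(C)(C)C)C[C@H]1C)N1[C@@H](C(C)C)CSC1=S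
F8 | step 32 | tert-butyl{2-[(2R,4R,5R)-5-[(2R,3R,4R,5E)-6-iodo-4-methyl-3-[(triethylsilyl)oxy]hept-5-en-2-yl]-2,4-dimethyloxolan-2-yl]ethoxy}dimethylsilane | I/C(C)=C/[C@@H](C)[C@@H](O[Si](CC)(CC)CC)[C@H](C)[C@@H]1O[C@@](C)(CCO[Si](C)(C)C(C)(C)C)C[C@H]1C
F9 | step 32 | tributyl[(2E,4R,5R,6R)-6-[(2R,3R,5R)-5-{2-[(tert-butyldimethylsilyl)oxy]ethyl}-3,5-dimethyloxolan-2-yl]-4-methyl-5-[(triethylsilyl)oxy]hept-2-en-2-yl]stannane | CCCC[Sn](CCCC)(CCCC)/C(C)=C/[C@@H](C)[C@@H](O[Si](CC)(CC)CC)[C@H](C)[C@@H]1O[C@@](C)(CCO[Si](C)(C)C(C)(C)C)C[C@H]1C
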